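**Retrosynthetic overview**
- The last disconnection is the primary C4'-CH2O–acyl bond: target 25 comes from macrophorin A (18) and the half ester 23 made from (R)-mevalonolactone (esterification, then deallylation).
- The strategy rests on ring C (C1'–C6') being a masked 2,5-dialkylhydroquinone: the C6' ketone and C3' carbinol are para, the C11 methylene sits on C1' (ortho to C6') and the CH2O arm on C4' (ortho to C3'). The C1'–C2' oxirane and the C3' hydroxyl are added after dearomatisation to a quinone monoketal.
- Ring C is cut by a [3+2+1] Dötz benzannulation into the terminal alkyne C2'≡C1'–C11H2–C9 (6), one CO (C6') and a chromium alkenyl(methoxy)carbene (11) that supplies C3', C4', C5' and the CH2O arm.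
- Alkyne 6 keeps the C9–C11 bond of (+)-sclareolide, whose lactone carbonyl carbon becomes C1'. Rings A and B (trans-decalin) are bought, ring C is formed third and the oxirane fourth.

Key step: step 6

Locants: C1–C10 are the decalin carbons, C11 the methylene on C9, C12 the exocyclic methylene carbon on C8; C1'–C6' are ring C (C1' oxirane carbon bearing C11, C2' oxirane CH, C3' carbinol, C4' bearing CH2O, C5' vinylic CH, C6' ketone); C1''–C5'' are the glutarate carbons, C1'' being the ester carbonyl on the ring C arm.

Assumption: the facial sense of the tartrate-mediated epoxidation is assigned by analogy with other hydroxymethyl quinone monoketals. Diisopropyl L-tartrate is written for the oxirane of 16; the D-antipode would be used if a trial run shows the opposite sense (the two epoxides are diastereomers because of the terpene, so they can be told apart).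

**Route**

Step 1
Reactants: 1 (+)-sclareolide
Product: 2 sclareolide lactol (lactone C=O reduced to CH(OH); mixture of anomers)
Conditions: i-Bu2AlH (1.1 equiv), CH2Cl2, −78 °C; aq. KNaC4H4O6 (potassium sodium tartrate)
Reagents that add atoms: none
Why: Partial reduction of a γ-lactone with i-Bu2AlH at low temperature stops at the aluminium hemiacetal, which is released as the lactol on work-up; C5, C8, C9 and C10 are not touched.

Step 2
Reactants: 2 sclareolide lactol
Product: 4 11-ethynyldriman-8α-ol, via hydroxy aldehyde 3 (not isolated)
Conditions: dimethyl (1-diazo-2-oxopropyl)phosphonate (2 equiv), K2CO3 (3 equiv), MeOH, 0 °C → rt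
Reagents that add atoms: Ohira–Bestmann reagent, dimethyl (1-diazo-2-oxopropyl)phosphonate, CC(=O)C(=[N+]=[N-])P(=O)(OC)OC
Why: Seyferth–Gilbert homologation in the Ohira–Bestmann variant: the lactol equilibrates with the ring-opened aldehyde 3, which is trapped by the diazomethylphosphonate anion and converted through the diazoalkene and a 1,2-hydrogen shift into the terminal alkyne; the tertiary C8 hydroxyl and all stereocentres should stay as they are.

Step 3
Reactants: 4 11-ethynyldriman-8α-ol
Product: 6 11-ethynyldrim-8(12)-ene, via chlorosulfite ester 5 (not isolated)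
Conditions: SOCl2 (1.5 equiv), pyridine (6 equiv), CH2Cl2, −78 °C; chromatography on AgNO3/SiO2
Reagents that add atoms: none
Why: Base-induced anti elimination of the chlorosulfite of an equatorial tertiary alcohol: only the C12 methyl hydrogens can lie antiperiplanar to the C8–O bond, so the exocyclic alkene should predominate, and the minor ring-alkene isomers are removed by argentation chromatography.

Step 4
Reactants: 7 2-bromoprop-2-en-1-ol
Product: 8 (2-bromoallyloxy)(tert-butyl)dimethylsilane
Conditions: TBSCl (1.1 equiv), imidazole (1.5 equiv), CH2Cl2, 0 °C → rt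
Reagents that add atoms: tert-butyldimethylsilyl chloride, CC(C)(C)[Si](C)(C)Cl
Why: Standard silylation of a primary alcohol; the silyl ether survives the later neutral and oxidative steps and is removed by fluoride.

Step 5
Reactants: 8 (2-bromoallyloxy)(tert-butyl)dimethylsilane
Product: 11 pentacarbonyl{methoxy[3-(tert-butyldimethylsilyloxy)prop-1-en-2-yl]carbene}chromium, via alkenyllithium 9 (not isolated), via lithium acyl chromate 10 (not isolated)
Conditions: t-BuLi (2.0 equiv), Et2O, −78 °C; cannulated into Cr(CO)6 (1.0 equiv), Et2O–THF, −78 → 0 °C; solvent removed; Me3OBF4 (1.3 equiv), CH2Cl2, 0 °C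
Reagents that add atoms: chromium hexacarbonyl, O=C=[Cr](=C=O)(=C=O)(=C=O)(=C=O)=C=O; trimethyloxonium tetrafluoroborate, C[O+](C)C.F[B-](F)(F)F
Why: Fischer carbene synthesis: bromine–lithium exchange gives the alkenyllithium, which adds to a CO ligand of Cr(CO)6, and the acyl chromate is O-methylated by the oxonium salt; exchange in ether at −78 °C and inverse addition keep the anion from undergoing O-to-C silyl migration.

Step 6
Reactants: 6 11-ethynyldrim-8(12)-ene; 11 pentacarbonyl{methoxy[3-(tert-butyldimethylsilyloxy)prop-1-en-2-yl]carbene}chromium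
Product: 13 2-(drim-8(12)-en-11-yl)-4-methoxy-5-[(tert-butyldimethylsilyloxy)methyl]phenol, via arene Cr(CO)3 complex 12 (not isolated)
Conditions: 6 (1.0 equiv), 11 (1.3 equiv), degassed THF (0.05 M), 50 °C, argon; then air, Et2O, rt
Reagents that add atoms: none
Why: Thermal loss of one CO from 11 frees a site on chromium, the terminal alkyne of 6 inserts into the Cr=C bond with its CH terminus bonding to the carbene carbon (C2'–C3'), a CO ligand then inserts at the new carbene carbon to give a chromium-bound dienylketene (C1'–C6'), and this closes and tautomerises to the phenol, first held as the Cr(CO)3 complex 12, which air strips. The closest known reaction type is the Dötz benzannulation of alpha-substituted alkenyl(methoxy)carbene chromium complexes with terminal alkynes, which gives 4-methoxyphenols. Ring C, the only ring formed, is closed by a six-electron electrocyclisation of the dienylketene that makes the C5'–C6' bond between the ketene carbon and the CH2 terminus of the alkenyl group, an all-carbon six-membered closure. No stereocentre is created, and C5, C9 and C10 are remote and untouched. The selectivity needed is the orientation of alkyne insertion; it is secured by the size difference between H and the C11 methylene carrying the decalin, which places the larger group next to the CO-derived carbon so that the free OH lies at C6' and the OMe at C3'. The hindered 1,1-disubstituted C8 methylene should not insert, and an alkenyl carbene without a beta substituent in THF is expected to give the phenol in preference to five-membered-ring or furan products.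

Step 7
Reactants: 13 2-(drim-8(12)-en-11-yl)-4-methoxy-5-[(tert-butyldimethylsilyloxy)methyl]phenol
Product: 14 2-(drim-8(12)-en-11-yl)-4,4-dimethoxy-5-[(tert-butyldimethylsilyloxy)methyl]cyclohexa-2,5-dien-1-one
Conditions: PhI(OAc)2 (1.1 equiv), MeOH, 0 °C
Reagents that add atoms: methanol, CO
Why: Oxidative dearomatisation of a para-methoxyphenol: the aryloxyiodane is attacked by methanol at the methoxy-bearing carbon, so the dimethyl ketal forms at C3' and the ketone at C6'; the isolated alkene reacts far more slowly than the phenol.

Step 8
Reactants: 14 2-(drim-8(12)-en-11-yl)-4,4-dimethoxy-5-[(tert-butyldimethylsilyloxy)methyl]cyclohexa-2,5-dien-1-one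
Product: 15 2-(drim-8(12)-en-11-yl)-5-(hydroxymethyl)-4,4-dimethoxycyclohexa-2,5-dien-1-one
Conditions: Bu4NF (1.2 equiv), AcOH (1.2 equiv), THF, 0 °C
Reagents that add atoms: none
Why: Fluoride cleavage of a primary silyl ether; buffering with acetic acid protects the base-sensitive dienone, and the ketal is stable to these conditions.

Step 9
Reactants: 15 2-(drim-8(12)-en-11-yl)-5-(hydroxymethyl)-4,4-dimethoxycyclohexa-2,5-dien-1-one
Product: 16 (1'R,2'S)-epoxy ketone monoketal (oxirane across C1'–C2', dimethyl ketal at C3', free CH2OH on C4', ketone at C6')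
Conditions: Ph3COOH (3 equiv), NaN(SiMe3)2 (2.2 equiv), diisopropyl L-tartrate (1.3 equiv), 4 Å molecular sieves, toluene, −55 °C; pH 7 buffer
Reagents that add atoms: trityl hydroperoxide, OOC(c1ccccc1)(c1ccccc1)c1ccccc1
Why: Hydroxyl-directed nucleophilic (Weitz–Scheffer type) epoxidation: the sodium alkoxide of the C4' hydroxymethyl, the tartrate and the trityl peroxide form one aggregate that delivers peroxide across the ketal carbon to C2', the unsubstituted beta carbon of the C6' enone (the other beta carbon, C4', is fully substituted), the enolate closes on oxygen with loss of trityloxide, and the tartrate chooses the ring face, so C1' and C2' are set together under reagent control.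

Step 10
Reactants: 16 (1'R,2'S)-epoxy ketone monoketal
Product: 17 (1'R,2'S)-epoxyquinone with free hydroxymethyl (ketones at C3' and C6')
Conditions: oxalic acid (10% aq.) on SiO2, CH2Cl2, rt
Reagents that add atoms: water, O
Why: Hydrolysis of a dimethyl ketal by a weak acid on wet silica; this acid should neither protonate the 1,1-disubstituted C8 alkene nor open the electron-poor oxirane next to the carbonyl groups.

Step 11
Reactants: 17 (1'R,2'S)-epoxyquinone with free hydroxymethyl
Product: 18 macrophorin A ((1'R,2'R,3'R)-epoxyquinol diol)
Conditions: NaBH(OAc)3 (3 equiv), AcOH (2 equiv), THF, 0 °C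
Reagents that add atoms: none
Why: Hydroxyl-directed (Evans–Saksena type) reduction: the borohydride bound to the C4' hydroxymethyl can deliver hydride only to the neighbouring C3' carbonyl (C6' is out of reach and screened by the quaternary C1'), and hydride should enter on the ring face opposite the oxirane oxygen, which places the new hydroxyl cis to the epoxide (3'R).

Step 12
Reactants: 19 (R)-mevalonolactone
Product: 21 allyl (R)-3,5-dihydroxy-3-methylpentanoate, via potassium mevalonate 20 (not isolated)
Conditions: KOH (1.0 equiv), MeOH–H2O, rt; evaporation; allyl bromide (1.2 equiv), DMF, rt; neutral work-up, used at once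
Reagents that add atoms: potassium hydroxide, [K+].[OH-]; allyl bromide, C=CCBr
Why: Saponification of the δ-lactone followed by SN2 O-alkylation of the carboxylate in a dipolar aprotic solvent; the tertiary carbinol centre is not involved, and immediate use limits relactonisation.

Step 13
Reactants: 21 allyl (R)-3,5-dihydroxy-3-methylpentanoate
Product: 23 (R)-5-(allyloxy)-3-hydroxy-3-methyl-5-oxopentanoic acid, via aldehyde 22 (not isolated)
Conditions: TEMPO (0.2 equiv), PhI(OAc)2 (2.2 equiv), MeCN–pH 7 phosphate buffer (1:1), 0 °C → rt
Reagents that add atoms: water, O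
Why: Oxoammonium (TEMPO) oxidation with PhI(OAc)2 as terminal oxidant: the primary alcohol is oxidised to aldehyde 22, whose hydrate is oxidised on to the acid in the same flask, while the tertiary alcohol and the allyl ester are inert.

Step 14
Reactants: 18 macrophorin A; 23 (R)-5-(allyloxy)-3-hydroxy-3-methyl-5-oxopentanoic acid
Product: 24 macrophorin D allyl ester (C5'' allyl ester, 3''S)
Conditions: 18 (1.0 equiv), 23 (1.05 equiv), EDC (1.1 equiv), DMAP (0.1 equiv), CH2Cl2, −20 → 0 °C
Reagents that add atoms: none
Why: Steglich-type carbodiimide esterification: the primary allylic hydroxyl is acylated much faster than the secondary C3' hydroxyl beside the oxirane or the tertiary hydroxyl of the acid, and the glutarate centre keeps its configuration because it is not part of the reacting carboxyl.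

Step 15
Reactants: 24 macrophorin D allyl ester
Product: 25 CNP0158101.1 (macrophorin D)
Conditions: Pd(PPh3)4 (2 mol %), PhSiH3 (2 equiv), CH2Cl2, 0 °C, short reaction time
Reagents that add atoms: none
Why: Tsuji–Trost type deallylation: zerovalent palladium ionises the unhindered terminal allyl ester to a π-allyl complex, which the silane reduces to propene under neutral conditions; the internal allylic ester on the trisubstituted ring alkene should ionise much more slowly.

**Compound list**
1 | (+)-sclareolide | C[C@@]12CC[C@H]3C(C)(C)CCC[C@]3(C)[C@H]1CC(=O)O2 | starting material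
2 | sclareolide lactol (anomeric mixture) | C[C@@]12CC[C@H]3C(C)(C)CCC[C@]3(C)[C@H]1CC(O)O2 | intermediate
3 | 8α-hydroxy aldehyde (ring-opened form of 2, CH2CHO on C9) | C[C@@]1(O)CC[C@H]2C(C)(C)CCC[C@]2(C)[C@H]1CC=O | intermediate
4 | 11-ethynyldriman-8α-ol | C[C@@]1(O)CC[C@H]2C(C)(C)CCC[C@]2(C)[C@H]1CC#C | intermediate
5 | chlorosulfite ester of 4 | C[C@@]1(OS(=O)Cl)CC[C@H]2C(C)(C)CCC[C@]2(C)[C@H]1CC#C | intermediate
6 | (5S,9S,10S)-11-ethynyldrim-8(12)-ene (albicanyl acetylene) | C=C1CC[C@H]2C(C)(C)CCC[C@]2(C)[C@H]1CC#C | intermediate
7 | 2-bromoprop-2-en-1-ol | C=C(Br)CO | starting material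
8 | (2-bromoallyloxy)(tert-butyl)dimethylsilane | C=C(Br)CO[Si](C)(C)C(C)(C)C | intermediate
9 | [3-(tert-butyldimethylsilyloxy)prop-1-en-2-yl]lithium | [Li]C(=C)CO[Si](C)(C)C(C)(C)C | intermediate
10 | lithium acyl chromate (Li+ −O–C(alkenyl)=Cr(CO)5) | [Li+].[O-]C(C(=C)CO[Si](C)(C)C(C)(C)C)=[Cr](=C=O)(=C=O)(=C=O)(=C=O)=C=O | intermediate
11 | pentacarbonyl{methoxy[3-(tert-butyldimethylsilyloxy)prop-1-en-2-yl]carbene}chromium | COC(=[Cr](=C=O)(=C=O)(=C=O)(=C=O)=C=O)C(=C)CO[Si](C)(C)C(C)(C)C | intermediate
12 | η6-arene Cr(CO)3 complex of phenol 13 (arene and Cr(CO)3 fragment written as two dot-joined parts) | C=C1CC[C@H]2C(C)(C)CCC[C@]2(C)[C@H]1Cc1cc(OC)c(CO[Si](C)(C)C(C)(C)C)cc1O.[Cr](=C=O)(=C=O)=C=O | intermediate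
13 | 2-(drim-8(12)-en-11-yl)-4-methoxy-5-[(tert-butyldimethylsilyloxy)methyl]phenol | C=C1CC[C@H]2C(C)(C)CCC[C@]2(C)[C@H]1Cc1cc(OC)c(CO[Si](C)(C)C(C)(C)C)cc1O | intermediate
14 | 2-(drim-8(12)-en-11-yl)-4,4-dimethoxy-5-[(tert-butyldimethylsilyloxy)methyl]cyclohexa-2,5-dien-1-one | C=C1CC[C@H]2C(C)(C)CCC[C@]2(C)[C@H]1CC1=CC(OC)(OC)C(CO[Si](C)(C)C(C)(C)C)=CC1=O | intermediate
15 | 2-(drim-8(12)-en-11-yl)-5-(hydroxymethyl)-4,4-dimethoxycyclohexa-2,5-dien-1-one | C=C1CC[C@H]2C(C)(C)CCC[C@]2(C)[C@H]1CC1=CC(OC)(OC)C(CO)=CC1=O | intermediate
16 | (1'R,2'S)-epoxy ketone monoketal; same spatial arrangement at C1' and C2' as in the target, the C2' descriptor differing only because C3' is a ketal | C=C1CC[C@H]2C(C)(C)CCC[C@]2(C)[C@H]1C[C@@]12O[C@@H]1C(OC)(OC)C(CO)=CC2=O | intermediate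
17 | (1'R,2'S)-epoxyquinone with hydroxymethyl on C4' | C=C1CC[C@H]2C(C)(C)CCC[C@]2(C)[C@H]1C[C@@]12O[C@@H]1C(=O)C(CO)=CC2=O | intermediate
18 | macrophorin A, (1'R,2'R,3'R), 3'-OH cis to the oxirane oxygen | C=C1CC[C@H]2C(C)(C)CCC[C@]2(C)[C@H]1C[C@@]12O[C@@H]1[C@H](O)C(CO)=CC2=O | intermediate
19 | (R)-mevalonolactone | C[C@@]1(O)CCOC(=O)C1 | starting material
20 | potassium (R)-mevalonate | [K+].[O-]C(=O)C[C@](C)(O)CCO | intermediate
21 | allyl (R)-3,5-dihydroxy-3-methylpentanoate | C=CCOC(=O)C[C@](C)(O)CCO | intermediate
22 | allyl (R)-3-hydroxy-3-methyl-5-oxopentanoate | C=CCOC(=O)C[C@](C)(O)CC=O | intermediate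
23 | (R)-5-(allyloxy)-3-hydroxy-3-methyl-5-oxopentanoic acid | C=CCOC(=O)C[C@](C)(O)CC(=O)O | intermediate
24 | macrophorin D allyl ester (3''S) | C=C1CC[C@H]2C(C)(C)CCC[C@]2(C)[C@H]1C[C@@]12O[C@@H]1[C@H](O)C(COC(=O)C[C@@](C)(O)CC(=O)OCC=C)=CC2=O | intermediate
25 | CNP0158101.1, macrophorin D, (5S,9S,10S,1'R,2'R,3'R,3''S) | C=C1CC[C@H]2C(C)(C)CCC[C@]2(C)[C@H]1C[C@@]12O[C@@H]1[C@H](O)C(COC(=O)C[C@@](C)(O)CC(=O)O)=CC2=O | target

**Step count**
Total: 15 steps. Longest linear sequence: 11 steps from (+)-sclareolide (steps 1, 2, 3, 6, 7, 8, 9, 10, 11, 14, 15).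

**Steps most likely to fail**
The benzannulation is ranked below these three because an unhindered alkenyl carbene with a terminal alkyne is the best-behaved substrate class for phenol formation.

Step 9. The risk is weak or wrongly oriented facial discrimination by the tartrate aggregate, together with slow peroxide addition because the alpha carbon C1' is substituted, so that background epoxidation can take over. The fallback sets out from 14 and gives up hydroxyl direction. Phase-transfer nucleophilic epoxidation of the silyl ether (t-BuOOH, aq. NaOH, toluene, N-benzylcinchonidinium chloride or its pseudoenantiomeric cinchoninium salt, chosen after a trial) should attack C2' on steric grounds alone and give the silyl-protected epoxy ketal F1. Because the decalin makes the two face isomers diastereomers, they can be separated on silica even if catalyst control is modest. Desilylation with Bu4NF/AcOH then returns to the route at 16.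

Step 11. The risk is poor facial selectivity of hydride delivery (entry syn to the oxirane). The fallback sets out from 17. If syn delivery dominates, the reduction is taken to the 3'-epimer of macrophorin A F2. A double Mitsunobu acylation (4-nitrobenzoic acid, PPh3, diisopropyl azodicarboxylate, THF, 0 °C) then inverts the secondary allylic C3' centre and acylates the primary hydroxyl, giving the bis(4-nitrobenzoate) with the target configuration F3. Brief methanolysis (K2CO3, MeOH, 0 °C) comes back to the route at 18.

Step 15. The risk is competing ionisation of the internal allylic ester by zerovalent palladium, which would expel the glutarate from ring C. The fallback sets out from 18 and avoids any carboxyl protecting group. Commercial 3-hydroxy-3-methylglutaric anhydride (1 equiv, catalytic DMAP, pyridine–CH2Cl2, 0 °C) should acylate the primary hydroxyl directly, giving 25 together with the 3''-epimer of the target F4. The two are separated by preparative reversed-phase HPLC, so the route is rejoined at 25 at the cost of stereocontrol at C3''.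

**Further compounds**
F1 | step 9 | silyl-protected (1'R,2'S)-epoxy ketone monoketal | C=C1CC[C@H]2C(C)(C)CCC[C@]2(C)[C@H]1C[C@@]12O[C@@H]1C(OC)(OC)C(CO[Si](C)(C)C(C)(C)C)=CC2=O
F2 | step 11 | 3'-epimer of macrophorin A (3'-OH trans to the oxirane oxygen) | C=C1CC[C@H]2C(C)(C)CCC[C@]2(C)[C@H]1C[C@@]12O[C@@H]1[C@@H](O)C(CO)=CC2=O
F3 | step 11 | macrophorin A bis(4-nitrobenzoate) | C=C1CC[C@H]2C(C)(C)CCC[C@]2(C)[C@H]1C[C@@]12O[C@@H]1[C@H](OC(=O)c3ccc(cc3)[N+](=O)[O-])C(COC(=O)c3ccc(cc3)[N+](=O)[O-])=CC2=O
F4 | step 15 | 3''-epimer of macrophorin D | C=C1CC[C@H]2C(C)(C)CCC[C@]2(C)[C@H]1C[C@@]12O[C@@H]1[C@H](O)C(COC(=O)C[C@](C)(O)CC(=O)O)=CC2=O
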